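Remark on numbering: atoms are numbered along the C22 chain (C-1 = carboxyl carbon, C-22 = methyl carbon of the ketone) and written with a hyphen (C-3); bare numbers (3) are compounds.

## Analysis of the target

The target is a C22 fatty acid in which C-3 and C-6 are bridged by a peroxide, so that the two oxygens, C-3, C-4, C-5 and C-6 form a 1,2-dioxane, the only ring. C-6 is a peroxyketal carbon (ring oxygen, OMe, C-5, C-7). C-3 is a secondary peroxy carbon that sits β to the C-1 carboxyl group. The chain also holds an (E)-enyne (C-10≡C-11, C-12=C-13) and a methyl ketone at C-21.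

There are two stereocentres, C-3 (S) and C-6 (R), 1,4-related across the ring. The methoxy group and the CH2CO2H arm are cis. This is the chair with axial OMe (anomeric effect) and both carbon substituents equatorial, the thermodynamically preferred isomer. Because C-6 is a ketal carbon it can be equilibrated by acid, so C-6 can be set by C-3. Only C-3 needs absolute control, and it has no neighbouring stereocentre to lean on.

The sensitive groups are:
- the O–O bond (phosphines, low-valent metals, hydrides, strong base);
- the peroxyketal (aqueous acid);
- the C-3–H and C-2–H bonds next to the peroxide (β-elimination, Kornblum–DeLaMare cleavage);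
- the enyne (ozone, diimide, hydrogenation);
- three carbonyl-level carbons (C-1, C-6, C-21) that must be told apart.

The difficulty is to place a peroxide oxygen on C-3 with absolute control while keeping the peroxide away from the carbon–carbon bond-forming steps. The route is tied to two features: C-3 is the β-carbon of a C-1 carbonyl group, hence a conjugate-addition site for a peroxide oxygen, and the C-6 peroxyketal of the 1,2-dioxane is a thermodynamic sink.

## Retrosynthetic reasoning

**16 ⇒ 15.** The two bonds from C-6 to oxygen (C-6–OO and C-6–OMe) are cut first. C-6 is the stereocentre that thermodynamics sets, so the ring is opened there and not at C-3. This leads to the acyclic keto acid 15, in which C-3 already carries the peroxide as a mixed peroxyketal whose carrier carbon also holds the methoxy group. Forward, acid has to move the peroxide terminus and the methoxy group from the carrier carbon to C-6 and let the C-6 epimers equilibrate to the cis isomer.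

**15 ⇒ 11 + 13.** The C-3–O bond is cut next, as an intermolecular conjugate addition of the hydroperoxide 13 to the enal 11, with the aldehyde 14 oxidised to the acid in the same flask. It is cut between two molecules and not as the ring closure for two reasons. A chiral amine can then set C-3 on a substrate with no other stereocentre, so there is no matched/mismatched pair. The peroxide also enters only in the penultimate step. The gain is large: 11 is achiral, has no O–O bond and already holds all 22 carbons. Forward, the reaction must add oxygen to C-3 with facial control and leave the O–O bond intact.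

**11 ⇒ 9.** The C-2=C-3 double bond is cut as an olefination of the keto aldehyde 10 with a two-carbon formyl ylide; 10 is released from the acetal 9. This places the enal last among the C–C steps and keeps C-3 masked during the fragment coupling.

**9 ⇒ 4 + 8.** The C-11–C-12 sp–sp2 bond is cut into the terminal alkyne 4 and the (E)-alkenyl iodide 8. The cut divides the chain into two halves of similar size, the E geometry is fixed beforehand in 8, and the coupling is done while no peroxide is present.

**4 ⇒ 1 + 2.** The C-5–C-6 bond is cut as an acylation of the organozinc reagent 2 by the acid chloride 3, made from the acid 1. This gives the C-6 ketone directly, with the C-3 aldehyde masked as the acetal and the alkyne left free.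

**8 ⇒ 7 ⇒ 6 ⇒ 5.** The C-12=C-13 bond comes from a one-carbon iodo-olefination of the aldehyde 7. 7 comes from the alcohol 6, and the C-21 ketone of 6 from the terminal alkene of 5.

**13 ⇒ 12.** The hydroperoxide 13 comes from a Criegee cleavage of the tetrasubstituted alkene 12 in the alcohol that supplies the methoxy group.

## Alternatives that were turned down

**Alternative 1:** the textbook route. The C-11–C-12 coupling comes last, and the ring is closed at C-3–O by a 6-exo-trig peroxy-Michael addition. The key step is the base-mediated cyclisation of the hydroperoxy ketal enoate A1 (from ozonolysis of a 6-methylidene enoate in methanol) to the dioxane ester A2. It was turned down for these reasons: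
- A1 has no source of absolute configuration, so A2 forms as a racemic mixture of C-3/C-6 diastereomers and needs a resolution.
- A chiral catalyst for the same closure would meet the racemic C-6 centre of A1 as a matched/mismatched pair.
- The ozonolysis must precede the enyne, so the peroxide has to survive Pd/Cu coupling and an ester hydrolysis β to the O–O bond.
- The sequence (methylenation, olefination, ozonolysis, cyclisation, equilibration, resolution, saponification, coupling) is longer than the route chosen.

**Alternative 2:** ring closure at C-3–O by substitution. The key step is a 6-exo-tet displacement, with inversion, of the C-3 sulfonate in A3 by its own C-6 hydroperoxy ketal to give the dioxane A4. It was turned down for these reasons: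
- The carboxyl group must be carried at the alcohol oxidation level (otherwise E1cB elimination of the sulfonate), which costs a protection, a deprotection and two oxidations.
- The carbinol of A3 needs a separate asymmetric reduction.
- A basic peroxide anion at a secondary sulfonate invites E2 elimination.
- The peroxide again precedes the fragment coupling, and the step count is about double.

**Alternative 3:** both C–O bonds at once. The key step is a [4+2] cycloaddition of singlet oxygen to the dienol ether A5 to give the 3,6-dihydro-1,2-dioxine A6, followed by diimide reduction of the ring double bond. It was turned down for these reasons: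
- A5 is achiral and nothing differentiates its faces, so A6 is racemic and the C-3 problem is unsolved.
- The electron-rich enol ether terminus diverts singlet oxygen to [2+2] and ene pathways.
- The trisubstituted terminus disfavours the s-cis conformer.
- Diimide would also reduce the alkyne, which forces extra protection.

Key step: step 8

Assumption: the zinc reagent 2 and both antipodes of the diarylprolinol silyl ether are taken as commercial; the (R)-antipode is assigned from the usual face-shielding model of its (E)-iminium ions, and the other antipode would be used if the sense proved opposite.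

## Route

Step 1
Reactants: 1 hex-5-ynoic acid; 2 [2-(1,3-dioxolan-2-yl)ethyl]zinc bromide (0.5 M in THF)
Product: 4 1-(1,3-dioxolan-2-yl)oct-7-yn-3-one, via hex-5-ynoyl chloride 3 (not isolated)
Conditions: (i) (COCl)2, cat. DMF, CH2Cl2, 0 °C → rt, evaporate; (ii) 2 (1.1 equiv), Pd(PPh3)4 (3 mol%), THF, 0 °C → rt
Reagents that add atoms: none
Why: Negishi acylation of an acid chloride; the alkylzinc halide tolerates the acetal, is too weak a base to deprotonate the terminal alkyne and does not add to the ketone formed.

Step 2
Reactants: 5 dec-9-en-1-ol
Product: 6 10-hydroxydecan-2-one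
Conditions: PdCl2 (10 mol%), CuCl (1 equiv), O2 (1 atm), DMF/H2O 7:1, rt
Reagents that add atoms: water, O
Why: Tsuji–Wacker oxidation; the terminal alkene should give the methyl ketone with Markovnikov selectivity, O2 being the terminal oxidant, and the primary alcohol is inert under these conditions.

Step 3
Reactants: 6 10-hydroxydecan-2-one
Product: 7 9-oxodecanal
Conditions: TEMPO (10 mol%), PhI(OAc)2 (1.1 equiv), CH2Cl2, rt
Reagents that add atoms: none
Why: TEMPO/hypervalent iodine oxidation stops at the aldehyde and does not enolise or touch the ketone.

Step 4
Reactants: 7 9-oxodecanal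
Product: 8 (10E)-11-iodoundec-10-en-2-one
Conditions: CrCl2 (6 equiv), CHI3 (2 equiv), THF/1,4-dioxane 1:6, 0 °C → rt
Reagents that add atoms: iodoform, IC(I)I
Why: Takai iodo-olefination; the gem-dichromium reagent reacts with the aldehyde much faster than with the ketone, and the E-alkenyl iodide should dominate, the dioxane co-solvent raising the E selectivity.

Step 5
Reactants: 4 1-(1,3-dioxolan-2-yl)oct-7-yn-3-one; 8 (10E)-11-iodoundec-10-en-2-one
Product: 9 (9E)-1-(1,3-dioxolan-2-yl)nonadec-9-en-7-yne-3,18-dione
Conditions: Pd(PPh3)2Cl2 (2 mol%), CuI (4 mol%), Et3N (3 equiv), THF, rt, degassed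
Reagents that add atoms: none
Why: Sonogashira coupling forms C-11–C-12 with retention of the E geometry of 8; ketones and acetal are inert, and no peroxide is present yet, so phosphine, Pd and Cu do no harm.

Step 6
Reactants: 9 (9E)-1-(1,3-dioxolan-2-yl)nonadec-9-en-7-yne-3,18-dione
Product: 11 (2E,12E)-6,21-dioxodocosa-2,12-dien-10-ynal, via keto aldehyde 10 (not isolated)
Conditions: (i) TsOH·H2O (0.2 equiv), THF/H2O 3:1, 45 °C; (ii) NaHCO3 (0.3 equiv), then Ph3P=CHCHO (1.2 equiv), rt
Reagents that add atoms: (triphenylphosphoranylidene)acetaldehyde, O=CC=P(c1ccccc1)(c1ccccc1)c1ccccc1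
Why: Acetal hydrolysis followed in the same flask by a Wittig reaction with a stabilised ylide, which reacts only with the aldehyde of 10 (not with the two ketones) and should give the E-enal; trapping 10 at once limits aldol and furan formation of the 4-oxo aldehyde.

Step 7
Reactants: 12 2,3-dimethylbut-2-ene
Product: 13 2-hydroperoxy-2-methoxypropane
Conditions: O3, MeOH/CH2Cl2 1:4, −78 °C; N2 purge; kept and used as a solution
Reagents that add atoms: ozone, [O-][O+]=O; methanol, CO
Why: Criegee ozonolysis; the carbonyl oxide from the symmetrical alkene is trapped by methanol to give the α-methoxy hydroperoxide, a masked hydrogen peroxide that also carries the methoxy group needed later.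

Step 8
Reactants: 11 (2E,12E)-6,21-dioxodocosa-2,12-dien-10-ynal; 13 2-hydroperoxy-2-methoxypropane (2 equiv)
Product: 15 (3S,12E)-3-[(2-methoxypropan-2-yl)peroxy]-6,21-dioxodocos-12-en-10-ynoic acid, via peroxy aldehyde 14 (not isolated)
Conditions: (i) (R)-2-{bis[3,5-bis(trifluoromethyl)phenyl][(trimethylsilyl)oxy]methyl}pyrrolidine (10 mol%), PhCO2H (10 mol%), toluene, 0 °C; (ii) t-BuOH/H2O, 2-methylbut-2-ene (10 equiv), NaH2PO4/Na2HPO4 (pH 5), NaClO2 (3 equiv), 0 °C
Reagents that add atoms: sodium chlorite, [Na+].[O-]Cl=O
Why: The secondary amine condenses with enal 11 to an (E)-configured s-trans iminium ion, the hydroperoxide oxygen of 13 adds to C-3, the resulting enamine is protonated by the benzoic acid co-catalyst and hydrolysed to 14, and chlorite (Pinnick oxidation) then converts the aldehyde to the acid in the same flask, which removes 14 from the amine before it can form an enamine again. The closest known reaction type is the diarylprolinol silyl ether-catalysed enantioselective conjugate addition of alkyl hydroperoxides to α,β-unsaturated aldehydes, here with an α-alkoxyalkyl hydroperoxide as masked hydrogen peroxide. The step closes no ring: it forms the C-3–O bond and brings in both peroxide oxygens and the future methoxy group, and the 1,2-dioxane closes in step 9. The C-3 stereocentre is set by the catalyst alone: the diaryl(silyloxy)methyl group of the (R)-catalyst shields one face of the iminium ion, 13 should add to the open Si face of C-3, and this corresponds to 3S. The selectivity needed is 1,4-addition with the O–O bond kept, against Weitz–Scheffer collapse of the peroxy enamine to the epoxy aldehyde; the acid co-catalyst, the low temperature and the immediate oxidation are there to secure it. Chemoselectivity rests on the aldehyde being the only carbonyl group that forms an iminium ion at a useful rate, so the C-6 and C-21 ketones and the enyne should be spectators. The chlorite stage is buffered near pH 5 so that the acid-labile peroxyketal of 15 survives; partial loss would only anticipate step 9.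

Step 9
Reactants: 15 (3S,12E)-3-[(2-methoxypropan-2-yl)peroxy]-6,21-dioxodocos-12-en-10-ynoic acid
Product: 16 2-[(3S,6R)-6-methoxy-6-[(6E)-15-oxohexadec-6-en-4-yn-1-yl]-1,2-dioxan-3-yl]acetic acid
Conditions: CSA (0.1 equiv), MeOH (0.2 equiv, shuttle), CH2Cl2 (0.02 M), 0 °C → rt
Reagents that add atoms: none
Why: Acid-catalysed peroxyketal exchange: the acyclic peroxyketal ionises and frees the C-3 hydroperoxide, which adds 6-exo-trig to the C-6 ketone, and the hemiketal takes up the methoxy group released from the carrier, acetone being the only by-product. Every event is reversible, so C-6 is set under thermodynamic control by C-3: the chair with axial OMe (anomeric effect) and both carbon substituents equatorial is the 3S,6R cis isomer, and C-3 is not touched. High dilution and the six-membered ring should keep the C-21 ketone out of the exchange.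

## Compound list

1 | hex-5-ynoic acid | C#CCCCC(=O)O | starting material
2 | [2-(1,3-dioxolan-2-yl)ethyl]zinc bromide | Br[Zn]CCC1OCCO1 | starting material
3 | hex-5-ynoyl chloride | C#CCCCC(=O)Cl | intermediate (not isolated)
4 | 1-(1,3-dioxolan-2-yl)oct-7-yn-3-one | C#CCCCC(=O)CCC1OCCO1 | intermediate
5 | dec-9-en-1-ol | C=CCCCCCCCCO | starting material
6 | 10-hydroxydecan-2-one | CC(=O)CCCCCCCCO | intermediate
7 | 9-oxodecanal | CC(=O)CCCCCCCC=O | intermediate
8 | (10E)-11-iodoundec-10-en-2-one | CC(=O)CCCCCCC/C=C/I | intermediate
9 | (9E)-1-(1,3-dioxolan-2-yl)nonadec-9-en-7-yne-3,18-dione | CC(=O)CCCCCCC/C=C/C#CCCCC(=O)CCC1OCCO1 | intermediate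
10 | (10E)-4,19-dioxoicos-10-en-8-ynal | CC(=O)CCCCCCC/C=C/C#CCCCC(=O)CCC=O | intermediate (not isolated)
11 | (2E,12E)-6,21-dioxodocosa-2,12-dien-10-ynal | CC(=O)CCCCCCC/C=C/C#CCCCC(=O)CC/C=C/C=O | intermediate
12 | 2,3-dimethylbut-2-ene | CC(C)=C(C)C | starting material
13 | 2-hydroperoxy-2-methoxypropane | COC(C)(C)OO | intermediate
14 | (3S,12E)-3-[(2-methoxypropan-2-yl)peroxy]-6,21-dioxodocos-12-en-10-ynal | CC(=O)CCCCCCC/C=C/C#CCCCC(=O)CC[C@@H](CC=O)OOC(C)(C)OC | intermediate (not isolated)
15 | (3S,12E)-3-[(2-methoxypropan-2-yl)peroxy]-6,21-dioxodocos-12-en-10-ynoic acid | CC(=O)CCCCCCC/C=C/C#CCCCC(=O)CC[C@@H](CC(=O)O)OOC(C)(C)OC | intermediate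
16 | 2-[(3S,6R)-6-methoxy-6-[(6E)-15-oxohexadec-6-en-4-yn-1-yl]-1,2-dioxan-3-yl]acetic acid | CO[C@@]1(CCCC#C/C=C/CCCCCCCC(C)=O)CC[C@@H](CC(=O)O)OO1 | target

## Step count and least certain steps

Total: 9 steps. Longest linear sequence: 7 steps (2, 3, 4, 5, 6, 8, 9); the branch from 1 has 5 steps (1, 5, 6, 8, 9).

**Step 8 (key step).** Most likely to go wrong is incomplete facial discrimination: the hydroperoxide is small and unhindered, and a slow uncatalysed addition or a reversible loss and re-addition of the peroxide at the enamine stage would lower the enantiomeric purity further. Collapse of the peroxy enamine to the epoxy aldehyde would cost material and is countered within the step by the acid co-catalyst, the low temperature and the immediate oxidation.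

The fallback sets out from 11 and comes back at 16, and replaces catalyst control by resolution. The addition is run without asymmetric induction (pyrrolidine, benzoic acid, then chlorite as in step 8). It gives, via racemic (12E)-3-[(2-methoxypropan-2-yl)peroxy]-6,21-dioxodocos-12-en-10-ynal F1, racemic (12E)-3-[(2-methoxypropan-2-yl)peroxy]-6,21-dioxodocos-12-en-10-ynoic acid F2. Ring closure under the conditions of step 9 gives racemic cis 2-[6-methoxy-6-[(6E)-15-oxohexadec-6-en-4-yn-1-yl]-1,2-dioxan-3-yl]acetic acid F3. The enantiomers of F3 are separated by preparative chromatography on a chiral stationary phase, and the (3S,6R) fraction is 16.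

**Step 9.** Most likely to go wrong is a misdirected or incomplete transfer. The freed hydroperoxide may be captured by the C-21 ketone of a second molecule (intermolecular peroxyketals, oligomers), the exchange may stall at the C-6 hemiketal, and prolonged acid may fragment the secondary hydroperoxide.

The fallback sets out from 4 and comes back at 16; the ring is closed on the short alkyne fragment, where C-6 is the only ketone, and the side chain is attached last. Hydrolysis and olefination of 4 as in step 6 give, via 4-oxonon-8-ynal F4, (2E)-6-oxoundec-2-en-10-ynal F5. The conditions of step 8 give, via (3S)-3-[(2-methoxypropan-2-yl)peroxy]-6-oxoundec-10-ynal F6, (3S)-3-[(2-methoxypropan-2-yl)peroxy]-6-oxoundec-10-ynoic acid F7. The conditions of step 9 give 2-[(3S,6R)-6-methoxy-6-(pent-4-yn-1-yl)-1,2-dioxan-3-yl]acetic acid F8. Sonogashira coupling of F8 with 8 (conditions of step 5, extra Et3N for the free acid) gives 16. The price is that the peroxyketal must then survive Pd/Cu and phosphine.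

**Step 4.** Most likely to go wrong is incomplete E selectivity of the iodo-olefination of an unbranched aliphatic aldehyde; the Z-iodide is hard to remove and would be carried into the enyne.

The fallback sets out from 7 and comes back at 8, and fixes the geometry by a syn addition to an alkyne. Homologation of 7 with dimethyl (1-diazo-2-oxopropyl)phosphonate (K2CO3, MeOH; aldehyde-selective) gives undec-10-yn-2-one F9. Pd-catalysed syn-hydrostannation (Bu3SnH, PdCl2(PPh3)2, THF) gives (10E)-11-(tributylstannyl)undec-10-en-2-one F10. Iododestannylation (I2, CH2Cl2, 0 °C) returns 8.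

## Further compounds

F1 | step 8 | (12E)-3-[(2-methoxypropan-2-yl)peroxy]-6,21-dioxodocos-12-en-10-ynal (racemate) | CC(=O)CCCCCCC/C=C/C#CCCCC(=O)CCC(CC=O)OOC(C)(C)OC
F2 | step 8 | (12E)-3-[(2-methoxypropan-2-yl)peroxy]-6,21-dioxodocos-12-en-10-ynoic acid (racemate) | CC(=O)CCCCCCC/C=C/C#CCCCC(=O)CCC(CC(=O)O)OOC(C)(C)OC
F3 | step 8 | 2-[6-methoxy-6-[(6E)-15-oxohexadec-6-en-4-yn-1-yl]-1,2-dioxan-3-yl]acetic acid (racemate of the cis isomer, 3S,6R and 3R,6S) | CO[C@@]1(CCCC#C/C=C/CCCCCCCC(C)=O)CC[C@@H](CC(=O)O)OO1.CO[C@]1(CCCC#C/C=C/CCCCCCCC(C)=O)CC[C@H](CC(=O)O)OO1
F4 | step 9 | 4-oxonon-8-ynal | C#CCCCC(=O)CCC=O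
F5 | step 9 | (2E)-6-oxoundec-2-en-10-ynal | C#CCCCC(=O)CC/C=C/C=O
F6 | step 9 | (3S)-3-[(2-methoxypropan-2-yl)peroxy]-6-oxoundec-10-ynal | C#CCCCC(=O)CC[C@@H](CC=O)OOC(C)(C)OC
F7 | step 9 | (3S)-3-[(2-methoxypropan-2-yl)peroxy]-6-oxoundec-10-ynoic acid | C#CCCCC(=O)CC[C@@H](CC(=O)O)OOC(C)(C)OC
F8 | step 9 | 2-[(3S,6R)-6-methoxy-6-(pent-4-yn-1-yl)-1,2-dioxan-3-yl]acetic acid | CO[C@@]1(CCCC#C)CC[C@@H](CC(=O)O)OO1
F9 | step 4 | undec-10-yn-2-one | CC(=O)CCCCCCCC#C
F10 | step 4 | (10E)-11-(tributylstannyl)undec-10-en-2-one | CC(=O)CCCCCCC/C=C/[Sn](CCCC)(CCCC)CCCC
A1 | alternative 1 | methyl (2E)-6-hydroperoxy-6-methoxyundec-2-en-10-ynoate (racemate) | C#CCCCC(OC)(OO)CC/C=C/C(=O)OC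
A2 | alternative 1 | methyl 2-[6-methoxy-6-(pent-4-yn-1-yl)-1,2-dioxan-3-yl]acetate (racemic mixture of diastereomers) | COC(=O)CC1CCC(OC)(CCCC#C)OO1
A3 | alternative 2 | (3R)-1-[(tert-butyldimethylsilyl)oxy]-6-hydroperoxy-6-methoxyundec-10-yn-3-yl methanesulfonate (both C-6 epimers) | C#CCCCC(OC)(OO)CC[C@H](CCO[Si](C)(C)C(C)(C)C)OS(C)(=O)=O
A4 | alternative 2 | tert-butyl{2-[(3S,6R)-6-methoxy-6-(pent-4-yn-1-yl)-1,2-dioxan-3-yl]ethoxy}dimethylsilane | CO[C@@]1(CCCC#C)CC[C@@H](CCO[Si](C)(C)C(C)(C)C)OO1
A5 | alternative 3 | methyl (3E,5Z)-6-methoxyundeca-3,5-dien-10-ynoate | COC(=O)C/C=C/C=C(\OC)CCCC#C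
A6 | alternative 3 | methyl 2-[6-methoxy-6-(pent-4-yn-1-yl)-3,6-dihydro-1,2-dioxin-3-yl]acetate (racemate) | COC(=O)CC1C=CC(OC)(CCCC#C)OO1
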